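The data were computed for an exercise, noise included.

A product that is merely being made cannot fall, yet in gamma J drops from 38.9% at 50.0 s to 6.8% at 120 s, so something is taking J away.

| flask | X | G | remark | time |
|---|---|---|---|---|
| epsilon | 2 mM | 1 µM | run made earlier |  |
| gamma | 2 mM | 4 µM | run made earlier |  |
| eta | 4 mM | 2 µM | run made earlier |  |
| flask | 2.0 mM | 2.0 µM |  | 2.5 min |

| run | time / s | J / % |
|---|---|---|
| epsilon | 10.0 | 7.9 |
| epsilon | 25.0 | 20.0 |
| epsilon | 50.0 | 33.1 |
| epsilon | 120 | 25.5 |
| gamma | 10.0 | 32.4 |
| gamma | 25.0 | 48.6 |
| gamma | 50.0 | 38.9 |
| gamma | 120 | 6.8 |
| eta | 10.0 | 6.9 |
| eta | 25.0 | 16.9 |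
| eta | 50.0 | 35.2 |
| eta | 120 | 31.7 |

(readings scatter by 0.5 percentage points)

- the best time, 2.5 min at the latest, for J
- the amount of J, in percent of the X charged, at that time
- earliest time at which at least nineteen twentieths of that best amount are there, in min
- latest time at which they still are, in min

- a reading or a percentage of J counts all its forms, free or not

How fast does J go? Taken as a first-order loss, those two gamma readings give a fall half-life of 27.8 s.

Why gamma? Its making should be over early: if the first reading of epsilon gives the start rate, that rate holds on unchanged and it goes with [G], which the ratio 4.10 between the first readings of gamma and epsilon supports for a fourfold [G], then gamma needs 31.6 s to pass its charge of X, which is shorter than 50.0 s.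

And the flask? At that rate it needs a feed time of 63.3 s, so I divide this by the half-life and call the result the feed count, the number of J half-lives that pass while the charge is being fed: 2.28.

But two readings prove no first order, so what is the count worth? As my own ordering, no more: gamma has 1.14 and a highest reading of 48.6%, epsilon has 4.55 and 33.1%, so I put the flask's best between those readings.

The forecast, which reads the fall as a straight line, says 42.5% at 0.48 min, and from 0.42 min to 0.66 min: “J is therefore removed by saturated G once X has gone, and X blocks this while present.”

The flask gives 41.8% at 0.703 min, and from 0.528 min to 0.923 min, so the height agrees with the forecast but the times come later.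

    X + G → J + G, rate k1*[X]*[G]/(1 + ([X]/Km1) + ([X]/Ksi1)^2) (4.90 mM, 1.70 mM, k = 24000 /M/s)
    X + J ⇌ L, settled at all times (K = 4400 /M)
    J → E (k = 0.0470 /s)

A count of 2.28 says that J goes while it is being made, and the run of this flask without the conversion of J into E gives the size of that one effect on the height, not the main reason for the flask's course: its highest J is 82.7% against 41.8%, about twice. The flask also holds L, which the count does not contain: 51.1% at 0.703 min, each L counting as two in that percentage.

The neighbour with 0.800 µM of G has a count of 5.69, higher than epsilon's, which points below epsilon's 33.1%; computed, its best is 32.3%.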